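**Plan**

1. Retrosynthesis: remove the two angelate esters; cut the cyclobutane bond between the CH that carries the seven-membered ring and the bridgehead next to the enone carbonyl (enolate displacement of a mesylate); cut the two bonds joining the methylcyclohexenone ring to the seven-membered ring (Diels–Alder); cut the two seven-ring bonds flanking the ketone-level carbon (oxyallyl cation plus 2-methylfuran).
2. Enabling feature: going round the seven-membered ring from the quaternary C(CH3)(CH2O) carbon, the next CH bears oxygen and the third carbon beyond it is the methyl-bearing cyclobutane carbon, with the cyclobutane CH closing the ring on the other side. With that CH at the ketone level, the ring is the opened form of an 8-oxabicyclo[3.2.1]octan-3-one whose oxygen bridge joined the CH–O and C–CH3 carbons.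
3. Forward order: a (4+3) cycloaddition makes the seven-membered ring, a silyl triflate opens the oxygen bridge to a hydroxy enone, a Diels–Alder reaction adds the six-membered ring, an intramolecular enolate alkylation closes the cyclobutane, and the angelates go on last.
4. Stereochemistry: the quaternary carbon and the carbinol are set relative to each other in the (4+3) step (chelated oxyallyl, compact transition state). A lipase resolution of the hydroxy enone selects the (6R,7S) series. The diene adds anti to the axial methyl on the quaternary carbon, and cis fusion plus SN2 inversion then fix the cage.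

Key step: step 3

Remark: compounds 3, 4 and 7 to 13 are racemic and their SMILES show the enantiomer that is carried on; the lipase is assumed to follow the usual preference for the (R)-carbinol when the larger carbinol substituent has the higher CIP rank.

**Route**

Step 1
Reactants: 1 benzyl alcohol; 2 3-methylbut-3-en-2-one
Product: 3 racemic 4-(benzyloxy)-3-methylbutan-2-one
Conditions: 1 (excess), KOt-Bu (cat.), THF, 0 °C to rt; AcOH quench
Reagents that add atoms: none
Why: Base-catalysed oxa-Michael addition of the alkoxide to the enone β-carbon; the addition is reversible, so excess alcohol and neutralisation before distillation should hold the adduct.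

Step 2
Reactants: 3 racemic 4-(benzyloxy)-3-methylbutan-2-one
Product: 4 racemic 4-(benzyloxy)-3-bromo-3-methylbutan-2-one
Conditions: Br2 (1.0 equiv), CH2Cl2, 0 °C, dark
Reagents that add atoms: bromine, BrBr
Why: Acid-autocatalysed α-bromination of a ketone in an aprotic solvent runs through the more substituted enol and should place bromine on the tertiary α-carbon, not on the methyl group.

Step 3
Reactants: 4 racemic 4-(benzyloxy)-3-bromo-3-methylbutan-2-one; 5 2-methylfuran
Product: 7 racemic 2-(benzyloxymethyl)-2,5-dimethyl-8-oxabicyclo[3.2.1]oct-6-en-3-one (C2 methyl on the side of the oxygen bridge), via lithium-bound oxyallyl cation 6 (not isolated)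
Conditions: 5 (5 equiv), Et3N (1.5 equiv), 3 M LiClO4 in Et2O, rt
Reagents that add atoms: none
Why: Et3N enolises 4 toward its methyl group and LiClO4 assists loss of bromide to give the oxyallyl cation 6, which adds across C2 and C5 of the furan in an asynchronous (4+3) cycloaddition, the known reaction of oxyallyl cations from α-halo ketones with furans under amine/LiClO4 conditions. The seven-membered carbocycle closes by intermolecular (4+3) annulation: the fully substituted terminus joins the unsubstituted furan α-carbon and the CH2 terminus the methylated one, while the furan oxygen stays as the one-atom bridge. The bridge ties C1 and C5 together, and the compact (boat-like) transition state usual for furan turns the oxyallyl substituent syn to the oxyallyl oxygen into the equatorial one at C2. Lithium chelation between that oxygen and the benzyl ether oxygen should put the benzyloxymethyl group there, so the C2 methyl ends axial, cis to the oxygen bridge, as the target requires. The step needs head-to-tail regiochemistry, which rests on the steric cost of joining the fully substituted terminus to the methylated furan carbon; the polar preference for a first bond between the CH2 terminus and furan C5 works against it, and this is the main risk. The adduct is racemic.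

Step 4
Reactants: 7 racemic 2-(benzyloxymethyl)-2,5-dimethyl-8-oxabicyclo[3.2.1]oct-6-en-3-one
Product: 9 racemic 2-(hydroxymethyl)-2,5-dimethyl-8-oxabicyclo[3.2.1]octan-3-one, via saturated benzyl ether 8 (not isolated)
Conditions: H2 (1 atm), 10% Pd/C, EtOH, rt
Reagents that add atoms: none
Why: Heterogeneous hydrogenation saturates the strained cis-alkene and then hydrogenolyses the benzyl ether, which is no longer needed as a chelating group, would not survive step 12 and could not be removed beside the final enone; no stereocentre is touched.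

Step 5
Reactants: 9 racemic 2-(hydroxymethyl)-2,5-dimethyl-8-oxabicyclo[3.2.1]octan-3-one
Product: 10 racemic 2-[(tert-butyldimethylsilyloxy)methyl]-2,5-dimethyl-8-oxabicyclo[3.2.1]octan-3-one
Conditions: TBSCl, imidazole, DMF, rt
Reagents that add atoms: tert-butyldimethylsilyl chloride, CC(C)(C)[Si](C)(C)Cl
Why: Standard silylation of a primary alcohol under non-basic conditions that leave the β-hydroxy ketone intact.

Step 6
Reactants: 10 racemic 2-[(tert-butyldimethylsilyloxy)methyl]-2,5-dimethyl-8-oxabicyclo[3.2.1]octan-3-one
Product: 13 racemic 7-[(tert-butyldimethylsilyloxy)methyl]-6-hydroxy-3,7-dimethylcyclohept-2-en-1-one (7-methyl cis to 6-OH), via trimethylsilyl enol ether 11 (not isolated), via ring-opened trimethylsilyl ether 12 (not isolated)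
Conditions: TMSOTf (1.3 equiv), Et3N (2 equiv), CH2Cl2, 0 °C to rt; then citric acid, MeOH, 0 °C
Reagents that add atoms: none
Why: Soft enolisation toward C4, the only enolisable α-carbon, followed by silyl-triflate-assisted β-elimination (E1cB type) of the bridging oxygen from the tertiary C5 is the known opening of 8-oxabicyclo[3.2.1]octan-3-ones to 4-silyloxycycloheptenones; no free alkoxide forms, so retro-aldol cleavage next to the quaternary carbon is avoided and both stereocentres are kept.

Step 7
Reactants: 13 racemic 7-[(tert-butyldimethylsilyloxy)methyl]-6-hydroxy-3,7-dimethylcyclohept-2-en-1-one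
Product: 14 (6R,7S)-6-acetoxy-7-[(tert-butyldimethylsilyloxy)methyl]-3,7-dimethylcyclohept-2-en-1-one
Conditions: Burkholderia cepacia lipase (Amano PS, immobilised), vinyl acetate, MTBE, 35 °C, to about half conversion
Reagents that add atoms: vinyl acetate, C=COC(C)=O
Why: Lipase-catalysed kinetic resolution by irreversible transesterification, a reaction type known for 3-hydroxy-2,2-disubstituted cycloalkanones; the (R)-carbinol should be acylated and the (6S,7R)-alcohol left behind and separated by chromatography.

Step 8
Reactants: 14 (6R,7S)-6-acetoxy-7-[(tert-butyldimethylsilyloxy)methyl]-3,7-dimethylcyclohept-2-en-1-one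
Product: 15 (6R,7S)-7-[(tert-butyldimethylsilyloxy)methyl]-6-hydroxy-3,7-dimethylcyclohept-2-en-1-one
Conditions: K2CO3 (cat.), MeOH, 0 °C
Reagents that add atoms: none
Why: Mild transesterification (methanolysis) of the acetate; the α-carbon is quaternary, so elimination is impossible, and low temperature should suppress retro-aldol opening.

Step 9
Reactants: 15 (6R,7S)-7-[(tert-butyldimethylsilyloxy)methyl]-6-hydroxy-3,7-dimethylcyclohept-2-en-1-one
Product: 16 (6R,7S)-6-(tert-butyldimethylsilyloxy)-7-[(tert-butyldimethylsilyloxy)methyl]-3,7-dimethylcyclohept-2-en-1-one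
Conditions: TBSOTf, 2,6-lutidine, CH2Cl2, −78 to 0 °C
Reagents that add atoms: tert-butyldimethylsilyl triflate, CC(C)(C)[Si](C)(C)OS(=O)(=O)C(F)(F)F
Why: Silyl triflate with a hindered pyridine base silylates the hindered secondary alcohol without generating an alkoxide; the bulky equatorial silyloxy group also fixes the ring conformer with the quaternary-carbon methyl axial.

Step 10
Reactants: 17 (E)-pent-3-en-2-one
Product: 18 (E)-2-(tert-butyldimethylsilyloxy)penta-1,3-diene
Conditions: TBSOTf, Et3N, Et2O, 0 °C
Reagents that add atoms: tert-butyldimethylsilyl triflate, CC(C)(C)[Si](C)(C)OS(=O)(=O)C(F)(F)F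
Why: Kinetic soft enolisation of an enone at its α'-methyl group gives the cross-conjugated 2-silyloxydiene with the alkene geometry retained.

Step 11
Reactants: 16 (6R,7S)-6-(tert-butyldimethylsilyloxy)-7-[(tert-butyldimethylsilyloxy)methyl]-3,7-dimethylcyclohept-2-en-1-one; 18 (E)-2-(tert-butyldimethylsilyloxy)penta-1,3-diene
Product: 19 cis-fused 2,7-bis(tert-butyldimethylsilyloxy)-6-[(tert-butyldimethylsilyloxy)methyl]-4,6,9a-trimethyl-1,4,4a,6,7,8,9,9a-octahydro-5H-benzo[7]annulen-5-one
Conditions: 18 (2 equiv), AlBr3/AlMe3 (10:1, substoichiometric), toluene/CH2Cl2, −20 to 0 °C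
Reagents that add atoms: none
Why: Lewis-acid-catalysed Diels–Alder reaction, with a mixed aluminium catalyst known to join hindered 2-silyloxydienes to β,β-disubstituted cycloalkenones: the diene CH2 terminus bonds to the enone β-carbon and the methyl-bearing terminus to the α-carbon, suprafacial addition makes the ring fusion cis, the diene should approach the face opposite the axial methyl of the quaternary carbon (the face that also carries the C7 silyloxy group), and the endo-derived centre at C4 is erased in step 14.

Step 12
Reactants: 19 cis-fused 2,7-bis(tert-butyldimethylsilyloxy)-6-[(tert-butyldimethylsilyloxy)methyl]-4,6,9a-trimethyl-1,4,4a,6,7,8,9,9a-octahydro-5H-benzo[7]annulen-5-one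
Product: 20 the corresponding benzo[7]annulen-5-ol (5-OH cis to the 6-methyl and to 4a-H)
Conditions: Li, NH3(l)/THF, t-BuOH (2 equiv), −78 °C; then NH4Cl
Reagents that add atoms: none
Why: Dissolving-metal reduction of the hindered ketone should give the thermodynamically preferred equatorial carbinol (an axial hydroxyl would be 1,3-diaxial to the ring CH2 on the quaternary fusion carbon), which is the epimer needed for backside displacement; the silyl enol ether masks the other carbonyl and, like the silyl ethers, is inert to these conditions.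

Step 13
Reactants: 20 benzo[7]annulen-5-ol
Product: 21 the corresponding benzo[7]annulen-5-yl methanesulfonate
Conditions: MsCl, Et3N, CH2Cl2, 0 °C
Reagents that add atoms: methanesulfonyl chloride, CS(=O)(=O)Cl
Why: Mesylation through sulfene is the standard way to sulfonylate a hindered secondary alcohol and proceeds with retention at carbon.

Step 14
Reactants: 21 benzo[7]annulen-5-yl methanesulfonate
Product: 22 7-(tert-butyldimethylsilyloxy)-6-[(tert-butyldimethylsilyloxy)methyl]-4,6,9a-trimethyl-2-oxo-2,4a,5,6,7,8,9,9a-octahydro-1H-benzo[7]annulen-5-yl methanesulfonate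
Conditions: Pd(OAc)2 (1.1 equiv), MeCN, rt to 40 °C
Reagents that add atoms: none
Why: Saegusa–Ito oxidation of the silyl enol ether; β-hydride elimination can only take the hydrogen on the methyl-bearing carbon, so the 3-methylcyclohexenone of the target forms regiospecifically and the inconsequential C4 stereocentre disappears.

Step 15
Reactants: 22 enone mesylate
Product: 24 5-(tert-butyldimethylsilyloxy)-6-[(tert-butyldimethylsilyloxy)methyl]-2,6,9-trimethyltricyclo[5.4.0.0(2,8)]undec-9-en-11-one, via potassium dienolate 23 (not isolated)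
Conditions: KN(SiMe3)2 (1.2 equiv), THF, −78 °C to rt
Reagents that add atoms: none
Why: Kinetic α'-deprotonation of the enone followed by intramolecular SN2 alkylation (4-exo-tet) of the equatorial mesylate is the known keto-sulfonate closure of bicyclo[3.1.1]heptanones; attack from the face of the six-membered ring inverts the carbinol carbon, and the cage allows only one configuration at the new bridgehead.

Step 16
Reactants: 24 bis-silyl tricyclic enone
Product: 25 5-hydroxy-6-(hydroxymethyl)-2,6,9-trimethyltricyclo[5.4.0.0(2,8)]undec-9-en-11-one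
Conditions: HF·pyridine, THF/pyridine, 0 °C to rt
Reagents that add atoms: none
Why: Buffered fluoride desilylation removes both silyl ethers in one operation without acid or base strong enough to disturb the strained enone.

Step 17
Reactants: 25 tricyclic diol; 26 angelic acid
Product: 29 5-(angeloyloxy)-6-(angeloyloxymethyl)-2,6,9-trimethyltricyclo[5.4.0.0(2,8)]undec-9-en-11-one (CNP0240716.2), via mixed anhydride 27 (not isolated), via primary monoangelate 28 (not isolated)
Conditions: 26 (5 equiv), 2,4,6-trichlorobenzoyl chloride, Et3N, toluene, rt; then 25, 80 °C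
Reagents that add atoms: none
Why: Yamaguchi-type mixed-anhydride esterification without a nucleophilic amine catalyst is the established way to acylate hindered alcohols with angelic acid while limiting Z-to-E isomerisation to the tiglate; the primary hydroxyl reacts first and the hindered secondary one on heating.

**Compound list**

1 | benzyl alcohol | OCc1ccccc1 | starting material
2 | 3-methylbut-3-en-2-one | CC(=O)C(C)=C | starting material
3 | racemic 4-(benzyloxy)-3-methylbutan-2-one | CC(=O)C(C)COCc1ccccc1 | intermediate
4 | racemic 4-(benzyloxy)-3-bromo-3-methylbutan-2-one | CC(=O)C(C)(Br)COCc1ccccc1 | intermediate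
5 | 2-methylfuran | Cc1ccco1 | starting material
6 | lithium-bound 1-(benzyloxymethyl)-1-methyl-2-oxyallyl cation | C=C(O[Li])[C+](C)COCc1ccccc1 | intermediate
7 | racemic 2-(benzyloxymethyl)-2,5-dimethyl-8-oxabicyclo[3.2.1]oct-6-en-3-one, C2 methyl axial and cis to the oxygen bridge | O(Cc1ccccc1)C[C@]1(C)C(=O)C[C@]2(C)C=C[C@H]1O2 | intermediate
8 | racemic 2-(benzyloxymethyl)-2,5-dimethyl-8-oxabicyclo[3.2.1]octan-3-one | O(Cc1ccccc1)C[C@]1(C)C(=O)C[C@]2(C)CC[C@H]1O2 | intermediate
9 | racemic 2-(hydroxymethyl)-2,5-dimethyl-8-oxabicyclo[3.2.1]octan-3-one | OC[C@]1(C)C(=O)C[C@]2(C)CC[C@H]1O2 | intermediate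
10 | racemic 2-[(tert-butyldimethylsilyloxy)methyl]-2,5-dimethyl-8-oxabicyclo[3.2.1]octan-3-one | CC(C)(C)[Si](C)(C)OC[C@]1(C)C(=O)C[C@]2(C)CC[C@H]1O2 | intermediate
11 | trimethylsilyl enol ether of 10 (C3–C4 enol ether) | CC(C)(C)[Si](C)(C)OC[C@]1(C)C(O[Si](C)(C)C)=C[C@]2(C)CC[C@H]1O2 | intermediate
12 | racemic 7-[(tert-butyldimethylsilyloxy)methyl]-3,7-dimethyl-6-(trimethylsilyloxy)cyclohept-2-en-1-one | CC(C)(C)[Si](C)(C)OC[C@]1(C)C(=O)C=C(C)CC[C@H]1O[Si](C)(C)C | intermediate
13 | racemic 7-[(tert-butyldimethylsilyloxy)methyl]-6-hydroxy-3,7-dimethylcyclohept-2-en-1-one, 7-methyl cis to 6-OH | CC(C)(C)[Si](C)(C)OC[C@]1(C)C(=O)C=C(C)CC[C@H]1O | intermediate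
14 | (6R,7S)-6-acetoxy-7-[(tert-butyldimethylsilyloxy)methyl]-3,7-dimethylcyclohept-2-en-1-one | CC(C)(C)[Si](C)(C)OC[C@]1(C)C(=O)C=C(C)CC[C@H]1OC(C)=O | intermediate
15 | (6R,7S)-7-[(tert-butyldimethylsilyloxy)methyl]-6-hydroxy-3,7-dimethylcyclohept-2-en-1-one | CC(C)(C)[Si](C)(C)OC[C@]1(C)C(=O)C=C(C)CC[C@H]1O | intermediate
16 | (6R,7S)-6-(tert-butyldimethylsilyloxy)-7-[(tert-butyldimethylsilyloxy)methyl]-3,7-dimethylcyclohept-2-en-1-one | CC(C)(C)[Si](C)(C)OC[C@]1(C)C(=O)C=C(C)CC[C@H]1O[Si](C)(C)C(C)(C)C | intermediate
17 | (E)-pent-3-en-2-one | C/C=C/C(C)=O | starting material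
18 | (E)-2-(tert-butyldimethylsilyloxy)penta-1,3-diene | C/C=C/C(=C)O[Si](C)(C)C(C)(C)C | intermediate
19 | cis-fused 2,7-bis(tert-butyldimethylsilyloxy)-6-[(tert-butyldimethylsilyloxy)methyl]-4,6,9a-trimethyl-1,4,4a,6,7,8,9,9a-octahydro-5H-benzo[7]annulen-5-one; 4a-H, 9a-methyl, 6-methyl and 7-O on one face, 4-H cis to 4a-H | CC(C)(C)[Si](C)(C)OC[C@]1(C)C(=O)[C@@H]2[C@H](C)C=C(O[Si](C)(C)C(C)(C)C)C[C@]2(C)CC[C@H]1O[Si](C)(C)C(C)(C)C | intermediate
20 | benzo[7]annulen-5-ol from 19, 5-OH cis to the 6-methyl and to 4a-H | CC(C)(C)[Si](C)(C)OC[C@]1(C)[C@@H](O)[C@@H]2[C@H](C)C=C(O[Si](C)(C)C(C)(C)C)C[C@]2(C)CC[C@H]1O[Si](C)(C)C(C)(C)C | intermediate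
21 | methanesulfonate of 20 | CC(C)(C)[Si](C)(C)OC[C@]1(C)[C@@H](OS(C)(=O)=O)[C@@H]2[C@H](C)C=C(O[Si](C)(C)C(C)(C)C)C[C@]2(C)CC[C@H]1O[Si](C)(C)C(C)(C)C | intermediate
22 | 7-(tert-butyldimethylsilyloxy)-6-[(tert-butyldimethylsilyloxy)methyl]-4,6,9a-trimethyl-2-oxo-2,4a,5,6,7,8,9,9a-octahydro-1H-benzo[7]annulen-5-yl methanesulfonate | CC(C)(C)[Si](C)(C)OC[C@]1(C)[C@@H](OS(C)(=O)=O)[C@@H]2C(C)=CC(=O)C[C@]2(C)CC[C@H]1O[Si](C)(C)C(C)(C)C | intermediate
23 | potassium cross-conjugated dienolate of 22 (C1–C2 enolate) | CC(C)(C)[Si](C)(C)OC[C@]1(C)[C@@H](OS(C)(=O)=O)[C@@H]2C(C)=CC([O-])=C[C@]2(C)CC[C@H]1O[Si](C)(C)C(C)(C)C.[K+] | intermediate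
24 | 5-(tert-butyldimethylsilyloxy)-6-[(tert-butyldimethylsilyloxy)methyl]-2,6,9-trimethyltricyclo[5.4.0.0(2,8)]undec-9-en-11-one | CC(C)(C)[Si](C)(C)OC[C@]1(C)[C@@H]2[C@H]3C(=O)C=C(C)[C@@H]2[C@@]3(C)CC[C@H]1O[Si](C)(C)C(C)(C)C | intermediate
25 | 5-hydroxy-6-(hydroxymethyl)-2,6,9-trimethyltricyclo[5.4.0.0(2,8)]undec-9-en-11-one | OC[C@]1(C)[C@@H]2[C@H]3C(=O)C=C(C)[C@@H]2[C@@]3(C)CC[C@H]1O | intermediate
26 | angelic acid, (Z)-2-methylbut-2-enoic acid | C/C=C(/C)C(=O)O | starting material
27 | angelic 2,4,6-trichlorobenzoic anhydride | C/C=C(/C)C(=O)OC(=O)c1c(Cl)cc(Cl)cc1Cl | intermediate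
28 | primary monoangelate of 25 | C/C=C(/C)C(=O)OC[C@]1(C)[C@@H]2[C@H]3C(=O)C=C(C)[C@@H]2[C@@]3(C)CC[C@H]1O | intermediate
29 | CNP0240716.2, 5-(angeloyloxy)-6-(angeloyloxymethyl)-2,6,9-trimethyltricyclo[5.4.0.0(2,8)]undec-9-en-11-one | C/C=C(/C)C(=O)OC[C@]1(C)[C@@H]2[C@H]3C(=O)C=C(C)[C@@H]2[C@@]3(C)CC[C@H]1OC(=O)/C(C)=C\C | target

**Step count**

Total steps: 17. Longest linear sequence: 16 (steps 1 to 9 and 11 to 17; step 10 makes the diene separately).

**Steps most likely to fail**

Step 3. The cycloaddition may take the opposite regiochemistry. If the first bond forms between the CH2 terminus of the cation and the unsubstituted, more nucleophilic α-carbon of 2-methylfuran, the fully substituted terminus ends on the methylated carbon; the furan could also capture the cation at C5 without ring closure. Loss of the chelation-based control at C2 would show up here as well.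
Fallback, from 4 back to 13: the cycloaddition is run with furan itself, where no regiochemical question exists, and the ring methyl is added afterwards. Compound 4 with furan, Et3N and LiClO4 in Et2O should give racemic 2-(benzyloxymethyl)-2-methyl-8-oxabicyclo[3.2.1]oct-6-en-3-one F1. Hydrogenation over Pd/C gives the saturated hydroxymethyl ketone F2, and TBSCl/imidazole gives its silyl ether F3. TMSOTf/Et3N opens the bridge to the ring-opened trimethylsilyl ether F4, an enone with a free β-position. Me2CuLi with Me3SiCl adds the methyl group in a 1,4 sense and gives the trimethylsilyl enol ether F5. Pd(OAc)2 in MeCN (Saegusa–Ito oxidation) re-forms the enone as 12, and citric acid in MeOH gives 13.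

Step 11. The cycloaddition may stall or the diene may be consumed by the Lewis acid, because both dienophile carbons are hindered (one becomes quaternary) and the silyl ethers can tie up the catalyst; a weaker facial preference than expected would also appear here.
Fallback, from 16 and 18 back to 19: the two bonds are made one after the other by polar steps. TiCl4-promoted Mukaiyama–Michael addition of 18 to 16 at −78 °C, followed by aqueous work-up, should give the open-chain diketone F6, whose new quaternary carbon carries an (E)-2-oxopent-3-enyl chain. KOt-Bu in t-BuOH/THF then closes the six-membered ring by intramolecular Michael addition of the ring-ketone enolate, which has only one enolisable position, to give the cis-fused bicyclic diketone F7. TBSOTf/Et3N enolises the unhindered ketone of the new ring away from the quaternary carbon and returns 19; either epimer at the methyl-bearing carbon is acceptable because that centre becomes trigonal in step 14.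

Step 15. Displacement at a secondary carbon flanked by a quaternary and a tertiary carbon may be slow, which gives time for proton transfer to the extended dienolate and loss of mesylate by vinylogous elimination; a wrong carbinol configuration from step 12 would show up here as complete failure to cyclise.
Fallback, from 19 back to 24: the cyclobutane bond is made by a Norrish–Yang photocyclisation, which does not depend on a carbinol configuration. Irradiation of ketone 19 (Pyrex, benzene) should abstract the allylic γ-hydrogen of the CH2 next to the silyl enol ether and close the 1,4-biradical to the tertiary cyclobutanol F8. Methyl chlorooxoacetate converts it into the methyl oxalate F9, and Bu3SnH/AIBN (Barton–McCombie-type radical deoxygenation) gives the tricyclic silyl enol ether F10; the cage allows only one configuration at the new CH. Pd(OAc)2 in MeCN then turns F10 into 24.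

**Further compounds**

F1 | step 3 | racemic 2-(benzyloxymethyl)-2-methyl-8-oxabicyclo[3.2.1]oct-6-en-3-one, methyl cis to the oxygen bridge | c1ccccc1COC[C@]1(C)C(=O)C[C@@H]2C=C[C@H]1O2
F2 | step 3 | racemic 2-(hydroxymethyl)-2-methyl-8-oxabicyclo[3.2.1]octan-3-one | OC[C@]1(C)C(=O)C[C@@H]2CC[C@H]1O2
F3 | step 3 | racemic 2-[(tert-butyldimethylsilyloxy)methyl]-2-methyl-8-oxabicyclo[3.2.1]octan-3-one | CC(C)(C)[Si](C)(C)OC[C@]1(C)C(=O)C[C@@H]2CC[C@H]1O2
F4 | step 3 | racemic 7-[(tert-butyldimethylsilyloxy)methyl]-7-methyl-6-(trimethylsilyloxy)cyclohept-2-en-1-one | CC(C)(C)[Si](C)(C)OC[C@]1(C)C(=O)C=CCC[C@H]1O[Si](C)(C)C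
F5 | step 3 | racemic 7-[(tert-butyldimethylsilyloxy)methyl]-3,7-dimethyl-1,6-bis(trimethylsilyloxy)cyclohept-1-ene, C3 as a mixture | CC(C)(C)[Si](C)(C)OC[C@]1(C)C(O[Si](C)(C)C)=CC(C)CC[C@H]1O[Si](C)(C)C
F6 | step 11 | 6-(tert-butyldimethylsilyloxy)-7-[(tert-butyldimethylsilyloxy)methyl]-3,7-dimethyl-3-[(E)-2-oxopent-3-enyl]cycloheptan-1-one | CC(C)(C)[Si](C)(C)OC[C@]1(C)C(=O)C[C@](C)(CC(=O)/C=C/C)CC[C@H]1O[Si](C)(C)C(C)(C)C
F7 | step 11 | cis-fused 7-(tert-butyldimethylsilyloxy)-6-[(tert-butyldimethylsilyloxy)methyl]-4,6,9a-trimethyloctahydro-1H-benzo[7]annulene-2,5-dione, C4 as a mixture | CC(C)(C)[Si](C)(C)OC[C@]1(C)C(=O)[C@@H]2C(C)CC(=O)C[C@]2(C)CC[C@H]1O[Si](C)(C)C(C)(C)C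
F8 | step 15 | tertiary cyclobutanol: 5,11-bis(tert-butyldimethylsilyloxy)-6-[(tert-butyldimethylsilyloxy)methyl]-2,6,9-trimethyltricyclo[5.4.0.0(2,8)]undec-10-en-7-ol | CC(C)(C)[Si](C)(C)OC[C@]1(C)[C@]2(O)[C@H]3C(O[Si](C)(C)C(C)(C)C)=C[C@@H](C)[C@@H]2[C@@]3(C)CC[C@H]1O[Si](C)(C)C(C)(C)C
F9 | step 15 | methyl oxalate of F8 | CC(C)(C)[Si](C)(C)OC[C@]1(C)[C@]2(OC(=O)C(=O)OC)[C@H]3C(O[Si](C)(C)C(C)(C)C)=C[C@@H](C)[C@@H]2[C@@]3(C)CC[C@H]1O[Si](C)(C)C(C)(C)C
F10 | step 15 | 5,11-bis(tert-butyldimethylsilyloxy)-6-[(tert-butyldimethylsilyloxy)methyl]-2,6,9-trimethyltricyclo[5.4.0.0(2,8)]undec-10-ene | CC(C)(C)[Si](C)(C)OC[C@]1(C)[C@@H]2[C@H]3C(O[Si](C)(C)C(C)(C)C)=C[C@@H](C)[C@@H]2[C@@]3(C)CC[C@H]1O[Si](C)(C)C(C)(C)C
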